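**Retrosynthetic overview**
1. Target 9 is cut into two molecules of the 8-O-4' neolignan 6 plus one water. The oxolane, the only ring made, is formed last by oxidative 8–8' dimerisation of the O-alkylated isoeugenol unit, hydration of the bis(quinone-methide-type) dication and 5-exo O-closure.
2. 6 comes from racemic aryloxy ketone 4 by asymmetric hydrogenation with dynamic kinetic resolution, which sets both side-chain centres (1R,2S).
3. 4 comes from (E)-isoeugenol 3 and bromo ketone 2 (Williamson ether synthesis); 2 comes from 3',4'-dimethoxypropiophenone 1.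
4. Ring order: all four benzene rings are bought; the oxolane is closed in the final step.

Assumption: the SMILES is read as both side chains (1R,2S) (erythro) and an oxolane core that is 2,3-trans-3,4-cis-4,5-trans (meso-type, so 2S,3S,4R,5R and 2R,3R,4S,5S describe the same compound); (E)-isoeugenol of at least 98 % E content is used.

**Route**

Step 1
Reactants: 1 1-(3,4-dimethoxyphenyl)propan-1-one
Product: 2 rac-2-bromo-1-(3,4-dimethoxyphenyl)propan-1-one
Conditions: CuBr2 (2.1 equiv), EtOAc/CHCl3 1:1, reflux, 3 h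
Reagents that add atoms: CuBr2 (copper dibromide), Br[Cu]Br
Why: Heterogeneous α-bromination of an aryl ketone through its copper-bound enol, which leaves the electron-rich ring alone; the new centre is racemic and is corrected in step 3.

Step 2
Reactants: 2 rac-2-bromo-1-(3,4-dimethoxyphenyl)propan-1-one; 3 (E)-isoeugenol (2-methoxy-4-[(E)-prop-1-en-1-yl]phenol)
Product: 4 rac-1-(3,4-dimethoxyphenyl)-2-{2-methoxy-4-[(E)-prop-1-en-1-yl]phenoxy}propan-1-one
Conditions: K2CO3 (1.5 equiv), acetone, reflux, N2, 6 h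
Reagents that add atoms: none
Why: Williamson ether synthesis, SN2 attack of the phenoxide on the carbonyl-activated secondary bromide; the E-propenyl group is untouched and the α-centre stays racemic and base-labile, which step 3 uses.

Step 3
Reactants: 4 rac-1-(3,4-dimethoxyphenyl)-2-{2-methoxy-4-[(E)-prop-1-en-1-yl]phenoxy}propan-1-one
Product: 6 (1R,2S)-1-(3,4-dimethoxyphenyl)-2-{2-methoxy-4-[(E)-prop-1-en-1-yl]phenoxy}propan-1-ol, via (S)-aryloxy ketone 5 (not isolated)
Conditions: H2 (10 atm), RuCl2[(R)-xylbinap][(R)-daipen] (0.5 mol %), KOtBu (20 mol %), iPrOH/THF 4:1, 25 °C, 12 h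
Reagents that add atoms: none
Why: Noyori-type asymmetric ketone hydrogenation with dynamic kinetic resolution: KOtBu racemises the α-aryloxy ketone through its enolate; the catalyst antipode that gives (S)-1-phenylethanol from acetophenone delivers hydride to the Si face of the carbonyl (C1 = R); and the anti (erythro) preference of this catalyst class for α-alkoxy and α-aryloxy ketones makes (S)-ketone 5 the fast-reacting enantiomer (C2 = S), while the C=C bond is not reduced.

Step 4
Reactants: 6 (1R,2S)-1-(3,4-dimethoxyphenyl)-2-{2-methoxy-4-[(E)-prop-1-en-1-yl]phenoxy}propan-1-ol (two molecules)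
Product: 9 (1R,2S)-1-(3,4-dimethoxyphenyl)-2-[4-[(2S,3S,4R,5R)-5-[4-[[(1R,2S)-1-(3,4-dimethoxyphenyl)-1-hydroxypropan-2-yl]oxy]-3-methoxyphenyl]-3,4-dimethyloxolan-2-yl]-2-methoxyphenoxy]propan-1-ol, via bis-benzylic dication 7 (not isolated), via hydroxy cation 8 (not isolated)
Conditions: graphite-felt anode held at +1.05 V vs Ag/AgCl, Pt cathode, undivided cell, LiClO4 (0.1 M), MeCN/H2O 9:1, 0.1 M in 6, N2, 0 °C, 1.1 F/mol, no base; then preparative HPLC
Reagents that add atoms: water, O
Why: Proposed new method: the 4-alkoxy-3-methoxy-β-methylstyrene unit of 6 is oxidised about 0.3 V below either veratryl ring, and its radical cation carries spin at C8 like the isoeugenol quinone-methide radical, so two units join C8–C8' to dication 7, the O-alkyl analogue of the biosynthetic bis-quinone methide; water adds to one benzylic cation (8) and the new hydroxyl closes 5-exo onto the other; closure is reversible in the unbuffered, anodically acidified medium, so each aryl group settles trans to its neighbouring methyl (C2, C5); the 3,4-cis relation comes only from unlike (meso) 8–8' coupling, which is not face-controlled (about 1:1 against like coupling is expected, the latter giving two all-trans-core diastereomers removed by HPLC); the side-chain centres are not touched; closest known reaction type is the anodic or aminium-salt radical-cation dimerisation of anethole-type 4-alkoxy-β-methylstyrenes with nucleophile capture (2,5-diaryl-3,4-dimethyloxolanes in wet MeCN).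

**Compound list**
1 | 1-(3,4-dimethoxyphenyl)propan-1-one | CCC(=O)c1ccc(OC)c(OC)c1 | starting material
2 | rac-2-bromo-1-(3,4-dimethoxyphenyl)propan-1-one | CC(Br)C(=O)c1ccc(OC)c(OC)c1 | intermediate
3 | (E)-isoeugenol, 2-methoxy-4-[(E)-prop-1-en-1-yl]phenol | C/C=C/c1ccc(O)c(OC)c1 | starting material
4 | rac-1-(3,4-dimethoxyphenyl)-2-{2-methoxy-4-[(E)-prop-1-en-1-yl]phenoxy}propan-1-one | C/C=C/c1ccc(OC(C)C(=O)c2ccc(OC)c(OC)c2)c(OC)c1 | intermediate
5 | (2S)-1-(3,4-dimethoxyphenyl)-2-{2-methoxy-4-[(E)-prop-1-en-1-yl]phenoxy}propan-1-one, the fast-reacting enantiomer of 4 | C/C=C/c1ccc(O[C@@H](C)C(=O)c2ccc(OC)c(OC)c2)c(OC)c1 | intermediate (not isolated)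
6 | (1R,2S)-1-(3,4-dimethoxyphenyl)-2-{2-methoxy-4-[(E)-prop-1-en-1-yl]phenoxy}propan-1-ol (erythro) | C/C=C/c1ccc(O[C@@H](C)[C@H](O)c2ccc(OC)c(OC)c2)c(OC)c1 | intermediate
7 | bis-benzylic dication: 2,3-dimethylbutane-1,4-diylium, unlike (meso-type) at C2/C3, carrying at C1 and at C4 a 3-methoxy-4-{[(1R,2S)-1-(3,4-dimethoxyphenyl)-1-hydroxypropan-2-yl]oxy}phenyl group | COc1ccc([C@@H](O)[C@H](C)Oc2ccc([CH+][C@@H](C)[C@@H](C)[CH+]c3ccc(O[C@@H](C)[C@H](O)c4ccc(OC)c(OC)c4)c(OC)c3)cc2OC)cc1OC | intermediate (not isolated)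
8 | hydroxy cation: monohydrate of 7, 4-hydroxy-2,3-dimethyl-1,4-diarylbutan-1-ylium with the same aryl groups, carbinol carbon in the configuration it has in 9 | COc1ccc([C@@H](O)[C@H](C)Oc2ccc([C@@H](O)[C@@H](C)[C@@H](C)[CH+]c3ccc(O[C@@H](C)[C@H](O)c4ccc(OC)c(OC)c4)c(OC)c3)cc2OC)cc1OC | intermediate (not isolated)
9 | (1R,2S)-1-(3,4-dimethoxyphenyl)-2-[4-[(2S,3S,4R,5R)-5-[4-[[(1R,2S)-1-(3,4-dimethoxyphenyl)-1-hydroxypropan-2-yl]oxy]-3-methoxyphenyl]-3,4-dimethyloxolan-2-yl]-2-methoxyphenoxy]propan-1-ol (CNP0116650.10) | COc1ccc([C@@H](O)[C@H](C)Oc2ccc([C@H]3O[C@@H](c4ccc(O[C@@H](C)[C@H](O)c5ccc(OC)c(OC)c5)c(OC)c4)[C@H](C)[C@@H]3C)cc2OC)cc1OC | target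

**Totals**
Total step count: 4. Longest linear sequence: 4 steps (1 → 2 → 4 → 6 → 9).

**Three steps most likely to fail**

Step 4 is the highest risk. The 8–8' coupling has no facial control, so 9 is expected to be at best about half of the oxolane fraction (roughly 15–25 % isolated). The benzylic cation can also be captured by the neighbouring arene (aryltetralin) instead of water. The fallback sets out from 2 and comes back at 9; it builds the core first and fixes the 8,8'-meso relation by crystallisation instead of by the coupling.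
- Commercial 1-(4-hydroxy-3-methoxyphenyl)propan-1-one is benzylated (BnBr, K2CO3, acetone) to 1-[4-(benzyloxy)-3-methoxyphenyl]propan-1-one F1.
- Its lithium enolate (LiN(iPr)2, THF, −78 °C) is coupled oxidatively with CuCl2. The meso isomer, meso-1,4-bis[4-(benzyloxy)-3-methoxyphenyl]-2,3-dimethylbutane-1,4-dione F2, is crystallised and the mother liquor is re-equilibrated with NaOMe.
- LiAlH4 in THF gives (2R,3S)-1,4-bis[4-(benzyloxy)-3-methoxyphenyl]-2,3-dimethylbutane-1,4-diol F3 as a carbinol-epimer mixture.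
- BF3·OEt2 in CH2Cl2 at 0 °C closes it by an SN1 path under thermodynamic control to meso-2,3-trans-3,4-cis-4,5-trans-2,5-bis[4-(benzyloxy)-3-methoxyphenyl]-3,4-dimethyloxolane F4.
- H2 over Pd/C in EtOAc removes the benzyl groups to give 4,4'-(meso-2,3-trans-3,4-cis-4,5-trans-3,4-dimethyloxolane-2,5-diyl)bis(2-methoxyphenol) F5.
- F5 is alkylated twice with 2 (K2CO3, acetone, reflux) to the bis(α-aryloxy ketone) F6, a mixture at the two α-centres.
- The step 3 hydrogenation conditions applied to F6 (double dynamic kinetic resolution) give 9.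

Step 3 is the next risk. The ketone may racemise too slowly, or the anti/syn ratio or the absolute sense may differ from the prediction. The fallback sets out from 3 and comes back at 6; it uses the chiral pool and a chelation-controlled reduction instead of catalyst control.
- Mitsunobu reaction of 3 with methyl (R)-lactate (PPh3, DIAD, THF, 0 °C, clean inversion) gives methyl (2S)-2-{2-methoxy-4-[(E)-prop-1-en-1-yl]phenoxy}propanoate F7.
- MeNH(OMe)·HCl and iPrMgCl in THF at −20 °C convert it into (2S)-N-methoxy-N-methyl-2-{2-methoxy-4-[(E)-prop-1-en-1-yl]phenoxy}propanamide F8.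
- 3,4-Dimethoxyphenylmagnesium bromide (THF, −20 °C) gives the (S)-ketone 5, which is isolated here.
- Zn(BH4)2 in Et2O at −30 °C reduces it through the five-membered chelate to the erythro alcohol 6.

Step 2 is the third risk. Under base and traces of air the propenylphenoxide of 3 can couple oxidatively to dehydrodiisoeugenol-type dimers, and 2 can lose HBr. The fallback sets out from 2 and comes back at 4; the propenyl group is brought in by cross-coupling after the ether is made.
- 2 alkylates 4-bromo-2-methoxyphenol (K2CO3, DMF, 25 °C) to rac-2-(4-bromo-2-methoxyphenoxy)-1-(3,4-dimethoxyphenyl)propan-1-one F9.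
- Suzuki–Miyaura coupling with potassium (E)-prop-1-enyltrifluoroborate (PdCl2(dppf), Cs2CO3, THF/H2O, 70 °C) gives 4.

**Further compounds**
F1 | step 4 | 1-[4-(benzyloxy)-3-methoxyphenyl]propan-1-one | CCC(=O)c1ccc(OCc2ccccc2)c(OC)c1
F2 | step 4 | meso-1,4-bis[4-(benzyloxy)-3-methoxyphenyl]-2,3-dimethylbutane-1,4-dione | O=C(c1ccc(OCc2ccccc2)c(OC)c1)[C@@H](C)[C@@H](C)C(=O)c1ccc(OCc2ccccc2)c(OC)c1
F3 | step 4 | (2R,3S)-1,4-bis[4-(benzyloxy)-3-methoxyphenyl]-2,3-dimethylbutane-1,4-diol, carbinol epimers | OC(c1ccc(OCc2ccccc2)c(OC)c1)[C@@H](C)[C@@H](C)C(O)c1ccc(OCc2ccccc2)c(OC)c1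
F4 | step 4 | meso-(2R,3R,4S,5S)-2,5-bis[4-(benzyloxy)-3-methoxyphenyl]-3,4-dimethyloxolane | COc1cc([C@H]2O[C@@H](c3ccc(OCc4ccccc4)c(OC)c3)[C@H](C)[C@@H]2C)ccc1OCc1ccccc1
F5 | step 4 | 4,4'-[meso-(2R,3R,4S,5S)-3,4-dimethyloxolane-2,5-diyl]bis(2-methoxyphenol) | COc1cc([C@H]2O[C@@H](c3ccc(O)c(OC)c3)[C@H](C)[C@@H]2C)ccc1O
F6 | step 4 | 2,2'-{[meso-(2R,3R,4S,5S)-3,4-dimethyloxolane-2,5-diyl]bis[(2-methoxy-4,1-phenylene)oxy]}bis[1-(3,4-dimethoxyphenyl)propan-1-one], mixture at both α-centres | COc1ccc(C(=O)C(C)Oc2ccc([C@H]3O[C@@H](c4ccc(OC(C)C(=O)c5ccc(OC)c(OC)c5)c(OC)c4)[C@H](C)[C@@H]3C)cc2OC)cc1OC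
F7 | step 3 | methyl (2S)-2-{2-methoxy-4-[(E)-prop-1-en-1-yl]phenoxy}propanoate | C/C=C/c1ccc(O[C@@H](C)C(=O)OC)c(OC)c1
F8 | step 3 | (2S)-N-methoxy-N-methyl-2-{2-methoxy-4-[(E)-prop-1-en-1-yl]phenoxy}propanamide | C/C=C/c1ccc(O[C@@H](C)C(=O)N(C)OC)c(OC)c1
F9 | step 2 | rac-2-(4-bromo-2-methoxyphenoxy)-1-(3,4-dimethoxyphenyl)propan-1-one | COc1cc(Br)ccc1OC(C)C(=O)c1ccc(OC)c(OC)c1
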